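**Plan**

- Retrosynthesis: after removal of the silyl group from the ring B phenol, ring A is opened at C1'–C2' and C5'–C6'. This leaves a terminal alkynyl ketone (C1', C6') and a four-carbon acetoacetate-derived diene (C2'–C5').
- Enabling feature: ring A carries the acyl group at C1', oxygen at C2' and C4', the prenyl (3-methylbut-2-enyl) group at C3' between the two oxygens, and hydrogen at C5' and C6'. This is the pattern of a 2-prenyl-1-methoxy-1,3-bis(silyloxy)buta-1,3-diene joined to the two alkyne carbons of an ynone.
- Further cuts: the ynone is cut at C(=O)–C≡C (ethynyl Grignard on a Weinreb amide) and at the Cα=Cβ alkene (Horner–Wadsworth–Emmons), back to 4-hydroxy-3-prenylbenzaldehyde. The diene is cut at its C2–prenyl bond, back to methyl acetoacetate.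
- Forward order: ring B is bought as 4-hydroxybenzaldehyde, prenylated, silylated and extended to the enamide and then the enynone. The diene is made in three steps. Ring A, the only ring formed, arises in the Diels–Alder/aromatisation, and desilylation ends the route.
- Stereochemistry: there is no stereocentre. The E enone alkene is set by the olefination in step 6 and carried through unchanged.

Key step: step 8

Remark on the chemistry: the geometry of the C2=C3 bond of 4 and of the ketene acetal C1=C2 bond of 5 is not controlled by the silylations. Both are carried as E/Z mixtures (SMILES without descriptor), which is harmless because neither double bond survives as a stereo-element once ring A is aromatic. Primed locants refer to ring A (the ring bearing the carbonyl), unprimed ones to ring B.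

**Route**

Step 1
Reactants: 1 methyl acetoacetate; 2 prenyl bromide (1-bromo-3-methylbut-2-ene)
Product: 3 methyl 2-acetyl-5-methylhex-4-enoate (racemic)
Conditions: NaH, THF, 0 °C; then 2, 0 °C → rt (1 in slight excess)
Reagents that add atoms: none
Why: Acetoacetic ester alkylation, in which the sodium enolate of the β-keto ester is C-alkylated by the primary allylic bromide in an SN2 reaction, the slight excess of 1 holding back dialkylation.

Step 2
Reactants: 3 methyl 2-acetyl-5-methylhex-4-enoate
Product: 4 methyl 2-(3-methylbut-2-enyl)-3-(trimethylsilyloxy)but-2-enoate (E/Z mixture)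
Conditions: Me3SiCl, Et3N, PhMe, rt
Reagents that add atoms: chlorotrimethylsilane, C[Si](C)(C)Cl
Why: Soft enolisation and O-silylation of the β-keto ester gives the ester-conjugated silyl enol ether, the usual first stage on the way to 1,3-bis(silyloxy)buta-1,3-dienes.

Step 3
Reactants: 4 methyl 2-(3-methylbut-2-enyl)-3-(trimethylsilyloxy)but-2-enoate
Product: 5 1-methoxy-2-(3-methylbut-2-enyl)-1,3-bis(trimethylsilyloxy)buta-1,3-diene (E/Z mixture at C1=C2)
Conditions: LiN(i-Pr)2, THF, −78 °C; then Me3SiCl, −78 °C → rt; used crude or after short-path distillation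
Reagents that add atoms: chlorotrimethylsilane, C[Si](C)(C)Cl
Why: Kinetic γ-deprotonation of the vinylogous ester at its C4 methyl group gives the lithium dienolate, which is silylated on the ester oxygen (silyl ketene acetal formation), as is established for 2-alkyl-substituted bis(silyloxy)dienes of this family.

Step 4
Reactants: 6 4-hydroxybenzaldehyde; 2 prenyl bromide
Product: 7 4-hydroxy-3-(3-methylbut-2-enyl)benzaldehyde
Conditions: KOH (10 % aq), 2 added dropwise, rt; then HCl (aq) to pH 5
Reagents that add atoms: none
Why: ortho-C-Allylation of a phenoxide in water, where hydrogen bonding to the phenoxide oxygen diverts the allylic bromide to ring carbon, the para position is blocked by the formyl group and the two ortho positions are equivalent, so one C-prenyl regioisomer is expected beside separable O-prenyl ether and recovered 6.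

Step 5
Reactants: 7 4-hydroxy-3-(3-methylbut-2-enyl)benzaldehyde
Product: 8 4-(tert-butyldimethylsilyloxy)-3-(3-methylbut-2-enyl)benzaldehyde
Conditions: t-BuMe2SiCl, imidazole, DMF, rt
Reagents that add atoms: tert-butyldimethylsilyl chloride, CC(C)(C)[Si](C)(C)Cl
Why: Imidazole-promoted silylation of the phenol gives an ether that is inert to the Grignard reagent and to silyl transfer from the diene and can later be removed by fluoride without the acid that would cyclise the ortho-prenylphenols to chromans.

Step 6
Reactants: 8 4-(tert-butyldimethylsilyloxy)-3-(3-methylbut-2-enyl)benzaldehyde; 9 diethyl [2-[methoxy(methyl)amino]-2-oxoethyl]phosphonate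
Product: 10 (2E)-3-[4-(tert-butyldimethylsilyloxy)-3-(3-methylbut-2-enyl)phenyl]-N-methoxy-N-methylprop-2-enamide
Conditions: NaH, THF, 0 °C → rt
Reagents that add atoms: none
Why: Horner–Wadsworth–Emmons olefination of an aromatic aldehyde with a stabilised amide phosphonate carbanion is reliably E-selective and sets the only stereo-element of the target.

Step 7
Reactants: 10 (2E)-3-[4-(tert-butyldimethylsilyloxy)-3-(3-methylbut-2-enyl)phenyl]-N-methoxy-N-methylprop-2-enamide; 11 ethynylmagnesium bromide
Product: 13 (1E)-1-[4-(tert-butyldimethylsilyloxy)-3-(3-methylbut-2-enyl)phenyl]pent-1-en-4-yn-3-one, via bromomagnesium hemiaminal chelate 12 (not isolated)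
Conditions: THF, −10 → 0 °C; then poured into cold 1 M HCl
Reagents that add atoms: none
Why: Weinreb ketone synthesis, in which the ethynyl Grignard reagent adds once to give the five-membered magnesium chelate 12, which collapses to the ynone only in the cold acidic quench, where the released amine is protonated and cannot add to the terminal ynone.

Step 8
Reactants: 5 1-methoxy-2-(3-methylbut-2-enyl)-1,3-bis(trimethylsilyloxy)buta-1,3-diene; 13 (1E)-1-[4-(tert-butyldimethylsilyloxy)-3-(3-methylbut-2-enyl)phenyl]pent-1-en-4-yn-3-one
Product: 16 4-O-(tert-butyldimethylsilyl)kanzonol C, via cyclohexa-1,4-diene cycloadduct 14 (not isolated), via 4'-O-trimethylsilyl ether 15 (not isolated)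
Conditions: 5 (2 equiv), PhMe, 0 → 40 °C; then citric acid (10 % aq), THF, 0 °C
Reagents that add atoms: none
Why: The electron-rich diene 5 and the electron-poor ynone 13 should combine in a normal-demand, concerted but strongly asynchronous [4+2] cycloaddition: the CH2 terminus (C4) of 5 bonds first to the unsubstituted alkyne carbon (C5'–C6'), and the ketene acetal carbon (C1) then bonds to the carbonyl-bearing alkyne carbon (C1'–C2'), closing the six-membered carbocycle 14 from four diene carbons and two alkyne carbons. The doubly allylic mixed ketal of 14 then loses Me3SiOMe with a 1,4-hydrogen shift to give the aromatic 15, whose 2'-OH is hydrogen-bonded to the ketone, and the citric acid wash hydrolyses the remaining aryl trimethylsilyl ether while leaving the tert-butyldimethylsilyl ether and both prenyl groups untouched. The closest known reaction type is the Diels–Alder benzannulation of 1-alkoxy-1,3-bis(silyloxy)buta-1,3-dienes with alkynyl ketones and propiolates, which gives acylresorcinols and resorcylates by loss of alcohol or alkoxysilane. No stereocentre is created that survives, since the ketal carbon of 14 is erased on aromatisation and the E alkene is a spectator. The regiochemistry (2'-OH next to the ketone, prenyl between the two oxygens) follows from pairing the most nucleophilic diene terminus with the β-carbon of the ynone. The step also needs the alkyne to react before the enone alkene, which is secured because the terminal ynone is unhindered and more electrophilic than the aryl-conjugated, β-substituted C=C, while the isolated prenyl alkenes are unactivated and the silylated ring B phenol cannot quench the diene.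

Step 9
Reactants: 16 4-O-(tert-butyldimethylsilyl)kanzonol C
Product: 17 kanzonol C
Conditions: Bu4NF, AcOH, THF, 0 °C
Reagents that add atoms: none
Why: Fluoride cleavage of the aryl silyl ether is driven by the strong Si–F bond, and the acetic acid buffer keeps the 2'-hydroxychalcone from closing to the flavanone by oxa-Michael addition.

**Compound list**

1 | methyl acetoacetate | COC(=O)CC(C)=O | starting material
2 | prenyl bromide (1-bromo-3-methylbut-2-ene) | CC(C)=CCBr | starting material
3 | methyl 2-acetyl-5-methylhex-4-enoate (racemic) | COC(=O)C(CC=C(C)C)C(C)=O | intermediate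
4 | methyl 2-(3-methylbut-2-enyl)-3-(trimethylsilyloxy)but-2-enoate (E/Z mixture) | COC(=O)C(CC=C(C)C)=C(C)O[Si](C)(C)C | intermediate
5 | 1-methoxy-2-(3-methylbut-2-enyl)-1,3-bis(trimethylsilyloxy)buta-1,3-diene (E/Z mixture at C1=C2) | COC(O[Si](C)(C)C)=C(CC=C(C)C)C(=C)O[Si](C)(C)C | intermediate
6 | 4-hydroxybenzaldehyde | O=Cc1ccc(O)cc1 | starting material
7 | 4-hydroxy-3-(3-methylbut-2-enyl)benzaldehyde | CC(C)=CCc1cc(C=O)ccc1O | intermediate
8 | 4-(tert-butyldimethylsilyloxy)-3-(3-methylbut-2-enyl)benzaldehyde | CC(C)=CCc1cc(C=O)ccc1O[Si](C)(C)C(C)(C)C | intermediate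
9 | diethyl [2-[methoxy(methyl)amino]-2-oxoethyl]phosphonate | CCOP(=O)(CC(=O)N(C)OC)OCC | starting material
10 | (2E)-3-[4-(tert-butyldimethylsilyloxy)-3-(3-methylbut-2-enyl)phenyl]-N-methoxy-N-methylprop-2-enamide | CON(C)C(=O)/C=C/c1ccc(O[Si](C)(C)C(C)(C)C)c(CC=C(C)C)c1 | intermediate
11 | ethynylmagnesium bromide | C#C[Mg]Br | starting material
12 | bromomagnesium salt of (1E)-1-[4-(tert-butyldimethylsilyloxy)-3-(3-methylbut-2-enyl)phenyl]-3-[methoxy(methyl)amino]pent-1-en-4-yn-3-ol (tetrahedral magnesium chelate, racemic) | C#CC(O[Mg]Br)(N(C)OC)/C=C/c1ccc(O[Si](C)(C)C(C)(C)C)c(CC=C(C)C)c1 | intermediate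
13 | (1E)-1-[4-(tert-butyldimethylsilyloxy)-3-(3-methylbut-2-enyl)phenyl]pent-1-en-4-yn-3-one | C#CC(=O)/C=C/c1ccc(O[Si](C)(C)C(C)(C)C)c(CC=C(C)C)c1 | intermediate
14 | (2E)-3-[4-(tert-butyldimethylsilyloxy)-3-(3-methylbut-2-enyl)phenyl]-1-[6-methoxy-5-(3-methylbut-2-enyl)-4,6-bis(trimethylsilyloxy)cyclohexa-1,4-dien-1-yl]prop-2-en-1-one (Diels–Alder adduct, racemic at the ketal carbon) | COC1(O[Si](C)(C)C)C(CC=C(C)C)=C(O[Si](C)(C)C)CC=C1C(=O)/C=C/c1ccc(O[Si](C)(C)C(C)(C)C)c(CC=C(C)C)c1 | intermediate
15 | (2E)-3-[4-(tert-butyldimethylsilyloxy)-3-(3-methylbut-2-enyl)phenyl]-1-[2-hydroxy-3-(3-methylbut-2-enyl)-4-(trimethylsilyloxy)phenyl]prop-2-en-1-one | CC(C)=CCc1cc(/C=C/C(=O)c2ccc(O[Si](C)(C)C)c(CC=C(C)C)c2O)ccc1O[Si](C)(C)C(C)(C)C | intermediate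
16 | 4-O-(tert-butyldimethylsilyl)kanzonol C, (2E)-3-[4-(tert-butyldimethylsilyloxy)-3-(3-methylbut-2-enyl)phenyl]-1-[2,4-dihydroxy-3-(3-methylbut-2-enyl)phenyl]prop-2-en-1-one | CC(C)=CCc1cc(/C=C/C(=O)c2ccc(O)c(CC=C(C)C)c2O)ccc1O[Si](C)(C)C(C)(C)C | intermediate
17 | kanzonol C, (2E)-1-[2,4-dihydroxy-3-(3-methylbut-2-enyl)phenyl]-3-[4-hydroxy-3-(3-methylbut-2-enyl)phenyl]prop-2-en-1-one | CC(C)=CCc1cc(/C=C/C(=O)c2ccc(O)c(CC=C(C)C)c2O)ccc1O | target

**Count**

Total steps: 9. Longest linear sequence: 6 steps (steps 4, 5, 6, 7, 8, 9, from 4-hydroxybenzaldehyde). The diene branch (steps 1–3) joins at step 8.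

**Steps most likely to fail, with fallbacks**

Step 8 (key step). The cross-conjugated enynone may be consumed by conjugate addition of the diene without ring closure, by reaction at the styryl alkene or by oligomerisation before the cycloaddition is complete. The fallback keeps the same ring closure but moves the chalcone alkene to a later bond formation. It sets out from diene 5, which is combined with commercial but-3-yn-2-one (excess, PhMe, 0 °C → rt), a small and robust ynone with no competing alkene. This should give the cycloadduct 1-[6-methoxy-5-(3-methylbut-2-enyl)-4,6-bis(trimethylsilyloxy)cyclohexa-1,4-dien-1-yl]ethanone F1. F1 is expected to lose Me3SiOMe to 1-[2-hydroxy-3-(3-methylbut-2-enyl)-4-(trimethylsilyloxy)phenyl]ethanone F2, and citric acid work-up should give 1-[2,4-dihydroxy-3-(3-methylbut-2-enyl)phenyl]ethanone F3. Claisen–Schmidt condensation of F3 with aldehyde 8 follows, using excess LiN(SiMe3)2 in THF (−78 °C → rt, then cold dilute HCl), a protocol that carries free phenols through as their lithium salts. It should deliver the chalcone 16, where the route is rejoined before step 9.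

Step 4. O-Alkylation and double alkylation of the phenoxide may outrun the mono ortho-C-alkylation, leaving little of the C-prenyl aldehyde. The fallback installs the prenyl group by a sigmatropic shift and sets out from 6. O-Alkylation with 3-chloro-3-methylbut-1-yne (CuCl2 cat., DBU, MeCN, 0 °C) should give 4-(2-methylbut-3-yn-2-yloxy)benzaldehyde F4. Semi-hydrogenation (H2, Pd/CaCO3 poisoned with Pb(OAc)2, quinoline, EtOAc) should give 4-(2-methylbut-3-en-2-yloxy)benzaldehyde F5. Aromatic Claisen rearrangement of F5 (PhNEt2, about 140 °C) transfers the allyl unit with transposition to the ortho carbon, so that the tertiary ether becomes the linear prenyl group. This gives 7, where the route is rejoined before step 5.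

Step 7. The liberated N,O-dimethylhydroxylamine or a second acetylide may add in conjugate fashion to the new terminal ynone during the reaction or the quench. The fallback forms the ynone by oxidation only after the amine has been removed and sets out from amide 10. Reduction with i-Bu2AlH (THF, −78 °C) should give (2E)-3-[4-(tert-butyldimethylsilyloxy)-3-(3-methylbut-2-enyl)phenyl]prop-2-enal F6. 1,2-Addition of 11 (THF, 0 °C) should give racemic (1E)-1-[4-(tert-butyldimethylsilyloxy)-3-(3-methylbut-2-enyl)phenyl]pent-1-en-4-yn-3-ol F7. Oxidation of this doubly activated allylic and propargylic alcohol with MnO2 (CH2Cl2, rt) should give 13, where the route is rejoined before step 8.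

**Further compounds**

F1 | step 8 | 1-[6-methoxy-5-(3-methylbut-2-enyl)-4,6-bis(trimethylsilyloxy)cyclohexa-1,4-dien-1-yl]ethanone (racemic) | CC(=O)C1=CCC(O[Si](C)(C)C)=C(CC=C(C)C)C1(OC)O[Si](C)(C)C
F2 | step 8 | 1-[2-hydroxy-3-(3-methylbut-2-enyl)-4-(trimethylsilyloxy)phenyl]ethanone | CC(=O)c1ccc(O[Si](C)(C)C)c(CC=C(C)C)c1O
F3 | step 8 | 1-[2,4-dihydroxy-3-(3-methylbut-2-enyl)phenyl]ethanone | CC(=O)c1ccc(O)c(CC=C(C)C)c1O
F4 | step 4 | 4-(2-methylbut-3-yn-2-yloxy)benzaldehyde | O=Cc1ccc(OC(C)(C)C#C)cc1
F5 | step 4 | 4-(2-methylbut-3-en-2-yloxy)benzaldehyde | O=Cc1ccc(OC(C)(C)C=C)cc1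
F6 | step 7 | (2E)-3-[4-(tert-butyldimethylsilyloxy)-3-(3-methylbut-2-enyl)phenyl]prop-2-enal | O=C/C=C/c1ccc(O[Si](C)(C)C(C)(C)C)c(CC=C(C)C)c1
F7 | step 7 | (1E)-1-[4-(tert-butyldimethylsilyloxy)-3-(3-methylbut-2-enyl)phenyl]pent-1-en-4-yn-3-ol (racemic) | C#CC(O)/C=C/c1ccc(O[Si](C)(C)C(C)(C)C)c(CC=C(C)C)c1
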